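**Plan**
- Retrosynthesis: the stilbene C=C is cut first (olefination of a C5 aldehyde), then the exocyclic CH2–O bond together with the C3–C3a bond of the dihydrobenzofuran, and last the O1–C2 aryl ether bond.
- Enabling feature: C3 is bonded to C3a of ring A and to an oxygenated exocyclic CH2. A radical at C3a can therefore add to a vinyl group on C2, and the CH2 radical that results can be capped by oxygen.
- Forward: a sinapyl-type carbonate (from syringaldehyde) and 5-iodovanillin are joined at O1–C2, the dihydrofuran ring is then closed onto ring A, and the resorcinol ring is attached last as a benzylphosphonate.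
- Stereochemistry: C2 (R) comes from an iridium-catalysed asymmetric allylic etherification, C3 (S) is relayed from C2 in the ring closure (trans), and the E alkene comes from the Horner–Wadsworth–Emmons step.

Key step: step 6

Assumption: in step 5 the (Ra,R,R) antipode of the phosphoramidite is taken to give the (R) ether, the usual sense of induction of this catalyst class with heteroatom nucleophiles; were the sense opposite, the (Sa,S,S) ligand would be used with no other change.

**Route**

Step 1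
Reactants: 1 syringaldehyde
Product: 2 3,5-dimethoxy-4-[(triisopropylsilyl)oxy]benzaldehyde
Conditions: TIPSCl, imidazole, DMF, rt
Reagents that add atoms: triisopropylsilyl chloride, CC(C)[Si](Cl)(C(C)C)C(C)C
Why: Imidazole-promoted O-silylation of the acidic phenol should give a silyl ether that tolerates the aryloxide, hydride, tin radical, hot acetic acid and carbanion conditions ahead and falls to fluoride at the end.

Step 2
Reactants: 2 3,5-dimethoxy-4-[(triisopropylsilyl)oxy]benzaldehyde
Product: 3 ethyl (E)-3-{3,5-dimethoxy-4-[(triisopropylsilyl)oxy]phenyl}prop-2-enoate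
Conditions: Ph3P=CHCO2Et, toluene, 90 °C
Reagents that add atoms: ethyl (triphenylphosphoranylidene)acetate, CCOC(=O)C=P(c1ccccc1)(c1ccccc1)c1ccccc1
Why: Wittig olefination with a stabilised ylide under neutral conditions should give the E cinnamate and leave the aryl silyl ether alone.

Step 3
Reactants: 3 ethyl (E)-3-{3,5-dimethoxy-4-[(triisopropylsilyl)oxy]phenyl}prop-2-enoate
Product: 4 (E)-3-{3,5-dimethoxy-4-[(triisopropylsilyl)oxy]phenyl}prop-2-en-1-ol
Conditions: i-Bu2AlH (2.5 equiv), CH2Cl2, −78 °C; aq. potassium sodium tartrate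
Reagents that add atoms: none
Why: 1,2-Reduction of the unsaturated ester by the aluminium hydride should stop at the allylic alcohol without touching the alkene or the silyl ether.

Step 4
Reactants: 4 (E)-3-{3,5-dimethoxy-4-[(triisopropylsilyl)oxy]phenyl}prop-2-en-1-ol
Product: 5 (E)-3-{3,5-dimethoxy-4-[(triisopropylsilyl)oxy]phenyl}prop-2-en-1-yl methyl carbonate
Conditions: ClCO2Me, pyridine, CH2Cl2, 0 °C
Reagents that add atoms: methyl chloroformate, COC(=O)Cl
Why: Acylation of the primary allylic alcohol installs the carbonate leaving group needed for ionisation by iridium in the next step.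

Step 5
Reactants: 5 (E)-3-{3,5-dimethoxy-4-[(triisopropylsilyl)oxy]phenyl}prop-2-en-1-yl methyl carbonate; 6 4-hydroxy-3-iodo-5-methoxybenzaldehyde (5-iodovanillin)
Product: 8 4-{[(1R)-1-{3,5-dimethoxy-4-[(triisopropylsilyl)oxy]phenyl}prop-2-en-1-yl]oxy}-3-iodo-5-methoxybenzaldehyde, via lithium 4-formyl-2-iodo-6-methoxyphenolate 7 (not isolated)
Conditions: 6, LiOtBu, THF, rt; then 5, [Ir(cod)Cl]2 (2 mol %), (Ra,R,R)-O,O'-(1,1'-binaphthalene-2,2'-diyl) N,N-bis(1-phenylethyl)phosphoramidite (4 mol %, catalyst pre-formed with n-PrNH2), THF, 50 °C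
Reagents that add atoms: none
Why: In this iridium-catalysed asymmetric allylic etherification the cyclometalated iridium phosphoramidite complex ionises the carbonate to an allyl iridium intermediate, which aryloxide 7 should attack at the aryl-substituted terminus to give the branched ether with C2 set by the chiral ligand, while the blocked ortho and para positions of the nucleophile exclude C-allylation and a later Claisen shift.

Step 6
Reactants: 8 4-{[(1R)-1-{3,5-dimethoxy-4-[(triisopropylsilyl)oxy]phenyl}prop-2-en-1-yl]oxy}-3-iodo-5-methoxybenzaldehyde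
Product: 11 (2R,3S)-2-{3,5-dimethoxy-4-[(triisopropylsilyl)oxy]phenyl}-7-methoxy-3-{[(2,2,6,6-tetramethylpiperidin-1-yl)oxy]methyl}-2,3-dihydro-1-benzofuran-5-carbaldehyde, via C3a-centred aryl radical 9 (not isolated), via cyclised primary alkyl radical 10 (not isolated)
Conditions: Bu3SnH (4 equiv, added in portions), TEMPO (6 equiv), benzene, 70 °C
Reagents that add atoms: TEMPO (2,2,6,6-tetramethylpiperidin-1-oxyl), CC1(C)CCCC(C)(C)N1[O]
Why: Bu3SnH is converted by TEMPO into Bu3Sn•, which abstracts iodine from C3a of ring A; the σ-aryl radical 9 adds to the internal carbon of the vinyl group on C2 and the primary radical 10 is captured at oxygen by the persistent nitroxide, so that the C3–C3a bond and the exocyclic CH2–O bond form in one operation. The closest known reaction type is the tin hydride–nitroxide mediated aryl radical cyclisation of ortho-iodoaryl allyl ethers and N-allylanilides with TEMPO trapping of the cyclised radical. The dihydrofuran ring closes in the 5-exo-trig mode. The new stereocentre C3 is set by the existing centre C2: in the chair-like transition state the C2 aryl group takes the pseudo-equatorial position away from the alkene terminus, so the forming CH2 group should end up trans to it, which is the (2R,3S) arrangement of the target. The step needs 5-exo rather than 6-endo closure, ring closure ahead of interception of 9 by TEMPO or a hydrogen donor, and retention at C2; the three-atom ortho tether ending in an unsubstituted terminal alkene makes the unimolecular 5-exo addition far faster than any bimolecular capture, the C2–H bond could only be reached through a strained 1,4-hydrogen shift, and the excess nitroxide should quench 10 before reduction or neophyl-type ring expansion can occur.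

Step 7
Reactants: 12 methyl 3,5-dihydroxybenzoate
Product: 13 methyl 3,5-bis[(triisopropylsilyl)oxy]benzoate
Conditions: TIPSCl (2.4 equiv), imidazole, DMF, rt
Reagents that add atoms: triisopropylsilyl chloride, CC(C)[Si](Cl)(C(C)C)C(C)C
Why: Imidazole-promoted silylation of both phenols gives base-stable ethers that share the final fluoride deprotection with the silyl group of ring C2-aryl.

Step 8
Reactants: 13 methyl 3,5-bis[(triisopropylsilyl)oxy]benzoate
Product: 14 {3,5-bis[(triisopropylsilyl)oxy]phenyl}methanol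
Conditions: i-Bu2AlH (2.5 equiv), CH2Cl2, −78 → 0 °C; aq. potassium sodium tartrate
Reagents that add atoms: none
Why: Hydride reduction of the benzoate ester to the benzylic alcohol is standard and should leave the aryl silyl ethers intact.

Step 9
Reactants: 14 {3,5-bis[(triisopropylsilyl)oxy]phenyl}methanol
Product: 15 1-(bromomethyl)-3,5-bis[(triisopropylsilyl)oxy]benzene
Conditions: Ph3PBr2, imidazole, CH2Cl2, 0 °C
Reagents that add atoms: dibromotriphenylphosphorane, BrP(Br)(c1ccccc1)(c1ccccc1)c1ccccc1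
Why: Appel-type deoxybromination through an alkoxyphosphonium ion should give the benzylic bromide under buffered conditions that spare the silyl ethers.

Step 10
Reactants: 15 1-(bromomethyl)-3,5-bis[(triisopropylsilyl)oxy]benzene
Product: 16 diethyl {3,5-bis[(triisopropylsilyl)oxy]benzyl}phosphonate
Conditions: P(OEt)3 (neat), 130 °C
Reagents that add atoms: triethyl phosphite, CCOP(OCC)OCC
Why: The Michaelis–Arbuzov reaction of a primary benzylic bromide with triethyl phosphite reliably gives the benzylphosphonate with loss of bromoethane.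

Step 11
Reactants: 11 (2R,3S)-2-{3,5-dimethoxy-4-[(triisopropylsilyl)oxy]phenyl}-7-methoxy-3-{[(2,2,6,6-tetramethylpiperidin-1-yl)oxy]methyl}-2,3-dihydro-1-benzofuran-5-carbaldehyde; 16 diethyl {3,5-bis[(triisopropylsilyl)oxy]benzyl}phosphonate
Product: 18 1-({(2R,3S)-5-[(E)-2-{3,5-bis[(triisopropylsilyl)oxy]phenyl}ethenyl]-2-{3,5-dimethoxy-4-[(triisopropylsilyl)oxy]phenyl}-7-methoxy-2,3-dihydro-1-benzofuran-3-yl}methoxy)-2,2,6,6-tetramethylpiperidine, via sodium phosphonate carbanion 17 (not isolated)
Conditions: 16, NaH, 15-crown-5 (cat.), THF, 0 °C; then 11, 0 °C → rt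
Reagents that add atoms: none
Why: Horner–Wadsworth–Emmons olefination of an aryl aldehyde with a benzylphosphonate carbanion should give the E stilbene, and the alkoxyamine, the silyl ethers and the non-acidic C2 and C3 centres are expected to be inert to the carbanion.

Step 12
Reactants: 18 the E stilbene alkoxyamine of step 11
Product: 19 {(2R,3S)-5-[(E)-2-{3,5-bis[(triisopropylsilyl)oxy]phenyl}ethenyl]-2-{3,5-dimethoxy-4-[(triisopropylsilyl)oxy]phenyl}-7-methoxy-2,3-dihydro-1-benzofuran-3-yl}methanol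
Conditions: Zn dust, AcOH/THF/H2O (3:1:1), 70 °C
Reagents that add atoms: none
Why: Dissolving-metal reduction cleaves the weak N–O bond of the alkoxyamine to release the primary alcohol, and it is placed after the olefination so that no aryl aldehyde is exposed to Zn, which could cause pinacol coupling.

Step 13
Reactants: 19 the tris-silylated primary alcohol of step 12
Product: 20 Gnetucleistol F, 5-[(E)-2-[(2R,3S)-2-(4-hydroxy-3,5-dimethoxyphenyl)-3-(hydroxymethyl)-7-methoxy-2,3-dihydro-1-benzofuran-5-yl]ethenyl]benzene-1,3-diol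
Conditions: Bu4NF, AcOH (1:1, 4 equiv), THF, 0 °C → rt
Reagents that add atoms: none
Why: Fluoride desilylation should remove all three aryl silyl ethers, and the acetic acid buffer keeps the phenol para to the C2–O1 bond protonated so that it cannot open the ring through a quinone methide and scramble C2.

**Compound list**
1 | syringaldehyde (4-hydroxy-3,5-dimethoxybenzaldehyde) | COc1cc(C=O)cc(OC)c1O | starting material
2 | 3,5-dimethoxy-4-[(triisopropylsilyl)oxy]benzaldehyde | COc1cc(C=O)cc(OC)c1O[Si](C(C)C)(C(C)C)C(C)C | intermediate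
3 | ethyl (E)-3-{3,5-dimethoxy-4-[(triisopropylsilyl)oxy]phenyl}prop-2-enoate | CCOC(=O)/C=C/c1cc(OC)c(O[Si](C(C)C)(C(C)C)C(C)C)c(OC)c1 | intermediate
4 | (E)-3-{3,5-dimethoxy-4-[(triisopropylsilyl)oxy]phenyl}prop-2-en-1-ol | OC/C=C/c1cc(OC)c(O[Si](C(C)C)(C(C)C)C(C)C)c(OC)c1 | intermediate
5 | (E)-3-{3,5-dimethoxy-4-[(triisopropylsilyl)oxy]phenyl}prop-2-en-1-yl methyl carbonate | COC(=O)OC/C=C/c1cc(OC)c(O[Si](C(C)C)(C(C)C)C(C)C)c(OC)c1 | intermediate
6 | 4-hydroxy-3-iodo-5-methoxybenzaldehyde (5-iodovanillin) | COc1cc(C=O)cc(I)c1O | starting material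
7 | lithium 4-formyl-2-iodo-6-methoxyphenolate | [Li+].COc1cc(C=O)cc(I)c1[O-] | intermediate
8 | 4-{[(1R)-1-{3,5-dimethoxy-4-[(triisopropylsilyl)oxy]phenyl}prop-2-en-1-yl]oxy}-3-iodo-5-methoxybenzaldehyde | COc1cc([C@@H](C=C)Oc2c(OC)cc(C=O)cc2I)cc(OC)c1O[Si](C(C)C)(C(C)C)C(C)C | intermediate
9 | C3a-centred aryl radical derived from 8 by loss of iodine | COc1cc([C@@H](C=C)Oc2c(OC)cc(C=O)c[c]2)cc(OC)c1O[Si](C(C)C)(C(C)C)C(C)C | intermediate
10 | cyclised primary alkyl radical (trans-2-aryl-5-formyl-7-methoxy-2,3-dihydrobenzofuran-3-yl)methyl | COc1cc([C@@H]2Oc3c(OC)cc(C=O)cc3[C@H]2[CH2])cc(OC)c1O[Si](C(C)C)(C(C)C)C(C)C | intermediate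
11 | (2R,3S)-2-{3,5-dimethoxy-4-[(triisopropylsilyl)oxy]phenyl}-7-methoxy-3-{[(2,2,6,6-tetramethylpiperidin-1-yl)oxy]methyl}-2,3-dihydro-1-benzofuran-5-carbaldehyde | COc1cc([C@@H]2Oc3c(OC)cc(C=O)cc3[C@H]2CON4C(C)(C)CCCC4(C)C)cc(OC)c1O[Si](C(C)C)(C(C)C)C(C)C | intermediate
12 | methyl 3,5-dihydroxybenzoate | COC(=O)c1cc(O)cc(O)c1 | starting material
13 | methyl 3,5-bis[(triisopropylsilyl)oxy]benzoate | COC(=O)c1cc(O[Si](C(C)C)(C(C)C)C(C)C)cc(O[Si](C(C)C)(C(C)C)C(C)C)c1 | intermediate
14 | {3,5-bis[(triisopropylsilyl)oxy]phenyl}methanol | OCc1cc(O[Si](C(C)C)(C(C)C)C(C)C)cc(O[Si](C(C)C)(C(C)C)C(C)C)c1 | intermediate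
15 | 1-(bromomethyl)-3,5-bis[(triisopropylsilyl)oxy]benzene | BrCc1cc(O[Si](C(C)C)(C(C)C)C(C)C)cc(O[Si](C(C)C)(C(C)C)C(C)C)c1 | intermediate
16 | diethyl {3,5-bis[(triisopropylsilyl)oxy]benzyl}phosphonate | CCOP(=O)(OCC)Cc1cc(O[Si](C(C)C)(C(C)C)C(C)C)cc(O[Si](C(C)C)(C(C)C)C(C)C)c1 | intermediate
17 | sodium salt of the benzylic carbanion of 16 | [Na+].CCOP(=O)(OCC)[CH-]c1cc(O[Si](C(C)C)(C(C)C)C(C)C)cc(O[Si](C(C)C)(C(C)C)C(C)C)c1 | intermediate
18 | 1-({(2R,3S)-5-[(E)-2-{3,5-bis[(triisopropylsilyl)oxy]phenyl}ethenyl]-2-{3,5-dimethoxy-4-[(triisopropylsilyl)oxy]phenyl}-7-methoxy-2,3-dihydro-1-benzofuran-3-yl}methoxy)-2,2,6,6-tetramethylpiperidine | COc1cc([C@@H]2Oc3c(OC)cc(/C=C/c4cc(O[Si](C(C)C)(C(C)C)C(C)C)cc(O[Si](C(C)C)(C(C)C)C(C)C)c4)cc3[C@H]2CON5C(C)(C)CCCC5(C)C)cc(OC)c1O[Si](C(C)C)(C(C)C)C(C)C | intermediate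
19 | {(2R,3S)-5-[(E)-2-{3,5-bis[(triisopropylsilyl)oxy]phenyl}ethenyl]-2-{3,5-dimethoxy-4-[(triisopropylsilyl)oxy]phenyl}-7-methoxy-2,3-dihydro-1-benzofuran-3-yl}methanol | COc1cc([C@@H]2Oc3c(OC)cc(/C=C/c4cc(O[Si](C(C)C)(C(C)C)C(C)C)cc(O[Si](C(C)C)(C(C)C)C(C)C)c4)cc3[C@H]2CO)cc(OC)c1O[Si](C(C)C)(C(C)C)C(C)C | intermediate
20 | Gnetucleistol F, 5-[(E)-2-[(2R,3S)-2-(4-hydroxy-3,5-dimethoxyphenyl)-3-(hydroxymethyl)-7-methoxy-2,3-dihydro-1-benzofuran-5-yl]ethenyl]benzene-1,3-diol | COc1cc([C@@H]2Oc3c(OC)cc(/C=C/c4cc(O)cc(O)c4)cc3[C@H]2CO)cc(OC)c1O | target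

**Step count**
Total: 13 steps. Longest linear sequence: 9 steps (steps 1–6 and 11–13, from syringaldehyde). Steps 7–10 build the phosphonate in a side branch.

**Steps most likely to fail**

Step 5. The hindered, weakly nucleophilic 2,6-disubstituted aryloxide may attack the allyl iridium intermediate slowly, and the doubly activated C2–O bond of the product may re-ionise, eroding branched selectivity and enantiomeric purity. The fallback sets out from allylic alcohol 4 and returns at 8. Sharpless asymmetric epoxidation (Ti(OiPr)4, D-(−)-diethyl tartrate, t-BuOOH, 4 Å sieves, CH2Cl2, −20 °C) should give [(2R,3R)-3-{3,5-dimethoxy-4-[(triisopropylsilyl)oxy]phenyl}oxiran-2-yl]methanol F1. Opening of the epoxide at its benzylic carbon by phenol 6 (as its caesium salt from Cs2CO3 in DMF, or with Ti(OiPr)4 assistance) proceeds with inversion and should give 4-{[(1S,2R)-1-{3,5-dimethoxy-4-[(triisopropylsilyl)oxy]phenyl}-2,3-dihydroxypropyl]oxy}-3-iodo-5-methoxybenzaldehyde F2. 1,1'-Thiocarbonyldiimidazole then converts the diol into the cyclic thiocarbonate 4-{[(S)-{3,5-dimethoxy-4-[(triisopropylsilyl)oxy]phenyl}[(4R)-2-thioxo-1,3-dioxolan-4-yl]methyl]oxy}-3-iodo-5-methoxybenzaldehyde F3. Corey–Winter fragmentation with hot P(OMe)3 unveils the vinyl group and delivers 8, with C2 fixed by the epoxide instead of by the catalyst.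

Step 6. The ring closure may discriminate poorly between the two faces of the vinyl group, so that trans control at C3 is incomplete. The fallback sets out from alcohol 19, carried through steps 11 and 12 as the mixture of C3 epimers, and returns at 19. Oxidation with Dess–Martin periodinane should give (2R,3R)-5-[(E)-2-{3,5-bis[(triisopropylsilyl)oxy]phenyl}ethenyl]-2-{3,5-dimethoxy-4-[(triisopropylsilyl)oxy]phenyl}-7-methoxy-2,3-dihydro-1-benzofuran-3-carbaldehyde F4 together with its C3 epimer. C3 is now enolisable, and DBU in CH2Cl2 should equilibrate the mixture to the more stable trans isomer; ring opening at C2 is not expected because it would be a disfavoured retro-5-endo process. NaBH4 in MeOH then returns trans 19. Control at C3 thus moves from the kinetic ring closure to a thermodynamic equilibration at the aldehyde oxidation level.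

Step 11. The strongly basic phosphonate carbanion may attack the aryl silyl ethers, or olefination of the electron-rich aldehyde may be slow enough for base-induced degradation to compete. The fallback sets out from aldehyde 11 and returns at 18. Wittig methylenation (Ph3PCH3Br, KOtBu, THF, 0 °C, brief exposure) should give 1-{[(2R,3S)-5-ethenyl-2-{3,5-dimethoxy-4-[(triisopropylsilyl)oxy]phenyl}-7-methoxy-2,3-dihydro-1-benzofuran-3-yl]methoxy}-2,2,6,6-tetramethylpiperidine F5. Commercial 5-iodoresorcinol is silylated (TIPSCl, imidazole, DMF) to 1-iodo-3,5-bis[(triisopropylsilyl)oxy]benzene F6. A Mizoroki–Heck coupling of the two (Pd(OAc)2, P(o-tol)3, Et3N, DMF, 90 °C) should form the E stilbene 18 under weakly basic conditions.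

**Further compounds**
F1 | step 5 | [(2R,3R)-3-{3,5-dimethoxy-4-[(triisopropylsilyl)oxy]phenyl}oxiran-2-yl]methanol | COc1cc([C@H]2O[C@@H]2CO)cc(OC)c1O[Si](C(C)C)(C(C)C)C(C)C
F2 | step 5 | 4-{[(1S,2R)-1-{3,5-dimethoxy-4-[(triisopropylsilyl)oxy]phenyl}-2,3-dihydroxypropyl]oxy}-3-iodo-5-methoxybenzaldehyde | COc1cc([C@@H]([C@H](O)CO)Oc2c(OC)cc(C=O)cc2I)cc(OC)c1O[Si](C(C)C)(C(C)C)C(C)C
F3 | step 5 | 4-{[(S)-{3,5-dimethoxy-4-[(triisopropylsilyl)oxy]phenyl}[(4R)-2-thioxo-1,3-dioxolan-4-yl]methyl]oxy}-3-iodo-5-methoxybenzaldehyde | COc1cc([C@@H]([C@H]3COC(=S)O3)Oc2c(OC)cc(C=O)cc2I)cc(OC)c1O[Si](C(C)C)(C(C)C)C(C)C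
F4 | step 6 | (2R,3R)-5-[(E)-2-{3,5-bis[(triisopropylsilyl)oxy]phenyl}ethenyl]-2-{3,5-dimethoxy-4-[(triisopropylsilyl)oxy]phenyl}-7-methoxy-2,3-dihydro-1-benzofuran-3-carbaldehyde | COc1cc([C@@H]2Oc3c(OC)cc(/C=C/c4cc(O[Si](C(C)C)(C(C)C)C(C)C)cc(O[Si](C(C)C)(C(C)C)C(C)C)c4)cc3[C@H]2C=O)cc(OC)c1O[Si](C(C)C)(C(C)C)C(C)C
F5 | step 11 | 1-{[(2R,3S)-5-ethenyl-2-{3,5-dimethoxy-4-[(triisopropylsilyl)oxy]phenyl}-7-methoxy-2,3-dihydro-1-benzofuran-3-yl]methoxy}-2,2,6,6-tetramethylpiperidine | COc1cc([C@@H]2Oc3c(OC)cc(C=C)cc3[C@H]2CON4C(C)(C)CCCC4(C)C)cc(OC)c1O[Si](C(C)C)(C(C)C)C(C)C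
F6 | step 11 | 1-iodo-3,5-bis[(triisopropylsilyl)oxy]benzene | Ic1cc(O[Si](C(C)C)(C(C)C)C(C)C)cc(O[Si](C(C)C)(C(C)C)C(C)C)c1
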